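**Retrosynthetic overview**

1. Target 23 ⇐ diol 22 (oxidation of the primary C17 alcohol only) ⇐ bis-silyl ether 21 ⇐ B-alkyl Suzuki coupling of the C9-vinyl decalin 17 with methyl (Z)-3-iodobut-2-enoate 19, which fixes the 13Z enoate.
2. 17 ⇐ octalin aldehyde 15 by hydrogenation of C6=C7 and methylenation of the C11 formyl group.
3. Rings A and B are formed together by an intramolecular Diels–Alder reaction of the acyclic (2E,8E,10E)-trienal 14: the diene terminus C5 (next to the C4 gem-dimethyl carbon) bonds to the enal β-carbon C10 (the future angular-methyl carbon) and closes ring A over the C1–C4 tether, while C8–C9 closes ring B.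
4. Enabling feature: the four contiguous ring-B stereocentres C5, C10, C9, C8 (C10 methyl, C9 chain and axial C8 carbon all cis, H5 trans), with C6–C7 as the only unsubstituted edge, are the aldehyde-endo adduct of an E-enal and an E,E-diene; the C3 oxygen on the tether relays the absolute configuration.
5. 14 ⇐ Heck coupling of vinyl enal 9 with alkenyl iodide 13; 9 ⇐ asymmetric reverse prenylation of aldehyde 4, made from geranyl acetate 1.

Key step: step 10

Remark: positions are cited in labdane numbering (ring A = C1–C5 and C10, ring B = C5–C10, C11/C12 = chain carbons, C17 = formyl carbon); (−)-Ipc2BH (from (+)-α-pinene), Cp2Zr(H)Cl and 9-BBN are taken as purchasable reagents.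

**Route**

Step 1
Reactants: 1 geranyl acetate
Product: 2 (±)-6,7-epoxygeranyl acetate
Conditions: mCPBA (1.05 equiv), NaHCO3, CH2Cl2, 0 °C
Reagents that add atoms: mCPBA, OOC(=O)c1cccc(Cl)c1
Why: Prilezhaev epoxidation should take the electron-rich 6,7-alkene in preference to the 2,3-alkene deactivated by the allylic acetate; the epoxide is racemic and its stereocentre is removed in step 2.

Step 2
Reactants: 2 (±)-6,7-epoxygeranyl acetate
Product: 4 (2E)-3-methyl-6-oxohex-2-en-1-yl acetate, via diol 3 (not isolated)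
Conditions: H5IO6 (1.1 equiv), THF/H2O, 0 °C to rt
Reagents that add atoms: none
Why: acidic periodate should open the epoxide to the vicinal diol and cleave it (Malaprade glycol cleavage) to the aldehyde and acetone without touching the acetate or the E-alkene.

Step 3
Reactants: 4 (2E)-3-methyl-6-oxohex-2-en-1-yl acetate
Product: 6 (2E,6R)-6-hydroxy-3,7,7-trimethylnona-2,8-dien-1-yl acetate, via borinate 5 (not isolated)
Conditions: (−)-Ipc2BH, 3-methylbuta-1,2-diene, THF, −25 °C; then 4, Et2O, −78 °C; then 30% H2O2, pH 7 phosphate buffer, MeOH, 0 °C to rt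
Reagents that add atoms: B-(3-methylbut-2-en-1-yl)diisopinocampheylborane, CC(C)=CCB([C@@H]1C[C@@H]2C[C@H]([C@H]1C)C2(C)C)[C@@H]1C[C@@H]2C[C@H]([C@H]1C)C2(C)C (formed in the flask from 3-methylbuta-1,2-diene, CC(C)=C=C)
Why: Brown asymmetric reverse prenylation through a chair Zimmerman–Traxler transition state should deliver the CMe2 carbon to the Si face of the aldehyde under control of the (+)-α-pinene-derived isopinocampheyl groups, setting C3 as R and creating the C4 quaternary carbon with its vinyl group, while the neutral oxidative work-up keeps the acetate.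

Step 4
Reactants: 6 (2E,6R)-6-hydroxy-3,7,7-trimethylnona-2,8-dien-1-yl acetate
Product: 7 (2E,6R)-6-[(tert-butyldimethylsilyl)oxy]-3,7,7-trimethylnona-2,8-dien-1-yl acetate
Conditions: TBSOTf (1.3 equiv), 2,6-lutidine, CH2Cl2, −78 to 0 °C
Reagents that add atoms: TBSOTf, CC(C)(C)[Si](C)(C)OS(=O)(=O)C(F)(F)F
Why: silylation with the silyl triflate should protect even this neopentyl-type secondary alcohol and install the bulky group that later steers the cycloaddition.

Step 5
Reactants: 7 (2E,6R)-6-[(tert-butyldimethylsilyl)oxy]-3,7,7-trimethylnona-2,8-dien-1-yl acetate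
Product: 8 (2E,6R)-6-[(tert-butyldimethylsilyl)oxy]-3,7,7-trimethylnona-2,8-dien-1-ol
Conditions: K2CO3 (0.2 equiv), MeOH, 0 °C to rt
Reagents that add atoms: none
Why: base-catalysed transesterification should remove the primary acetate and leave the hindered secondary silyl ether intact.

Step 6
Reactants: 8 (2E,6R)-6-[(tert-butyldimethylsilyl)oxy]-3,7,7-trimethylnona-2,8-dien-1-ol
Product: 9 (2E,6R)-6-[(tert-butyldimethylsilyl)oxy]-3,7,7-trimethylnona-2,8-dienal
Conditions: activated MnO2 (excess), CH2Cl2, rt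
Reagents that add atoms: none
Why: MnO2 allylic oxidation should give the E-enal with retention of geometry; the isolated vinyl group and the silyl ether are inert.

Step 7
Reactants: 10 prop-2-yn-1-ol
Product: 11 tert-butyldiphenyl(prop-2-yn-1-yloxy)silane
Conditions: TBDPSCl, imidazole, DMF, 0 °C to rt
Reagents that add atoms: TBDPSCl, CC(C)(C)[Si](Cl)(c1ccccc1)c1ccccc1
Why: standard silylation of a primary alcohol gives a robust ether that is not ionised by palladium or by the Lewis acid used later.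

Step 8
Reactants: 11 tert-butyldiphenyl(prop-2-yn-1-yloxy)silane
Product: 13 tert-butyl{[(2E)-3-iodoprop-2-en-1-yl]oxy}diphenylsilane, via alkenylzirconocene 12 (not isolated)
Conditions: Cp2Zr(H)Cl (1.2 equiv), THF, rt; then I2, 0 °C
Reagents that add atoms: iodine, II
Why: hydrozirconation adds Zr–H syn with zirconium on the terminal carbon, and iodinolysis with retention should give the E-alkenyl iodide only.

Step 9
Reactants: 9 (2E,6R)-6-[(tert-butyldimethylsilyl)oxy]-3,7,7-trimethylnona-2,8-dienal; 13 tert-butyl{[(2E)-3-iodoprop-2-en-1-yl]oxy}diphenylsilane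
Product: 14 (2E,6R,8E,10E)-6-[(tert-butyldimethylsilyl)oxy]-12-[(tert-butyldiphenylsilyl)oxy]-3,7,7-trimethyldodeca-2,8,10-trienal
Conditions: Pd(OAc)2 (10 mol %), Ag2CO3 (1.5 equiv), DMF, 50 °C, dark
Reagents that add atoms: none
Why: Mizoroki–Heck reaction: the alkenyl iodide adds oxidatively to zerovalent palladium, the terminal vinyl group inserts with the new bond at its unsubstituted carbon C6, and syn β-hydride elimination, possible only toward C6 because C4 is quaternary, should give the 8E,10E-diene while the trisubstituted enal does not insert and Ag2CO3 suppresses re-addition of the palladium hydride.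

Step 10
Reactants: 14 (2E,6R,8E,10E)-6-[(tert-butyldimethylsilyl)oxy]-12-[(tert-butyldiphenylsilyl)oxy]-3,7,7-trimethyldodeca-2,8,10-trienal
Product: 15 (1R,2R,4aS,6R,8aR)-6-[(tert-butyldimethylsilyl)oxy]-2-{[(tert-butyldiphenylsilyl)oxy]methyl}-5,5,8a-trimethyl-1,2,4a,5,6,7,8,8a-octahydronaphthalene-1-carbaldehyde
Conditions: Me2AlCl (50 mol %), CH2Cl2, −78 to −20 °C
Reagents that add atoms: none
Why: Coordination of Me2AlCl to the formyl oxygen lowers the LUMO of the E-enal, and the 8E,10E-diene adds across C9=C10 in a concerted, asynchronous intramolecular [4+2] cycloaddition (type 1 intramolecular Diels–Alder reaction of a 1,7,9-decatriene; closest precedent: Lewis-acid-promoted cyclisations of 2,8,10-trienals to trans-fused octalins) in which the bond from the diene terminus C5 to the β-carbon C10 is the more advanced one. Ring A (C1–C5, C10) closes as the six-membered ring spanned by the four-carbon tether C1–C4 when C5 bonds to C10, and ring B (C5–C10) closes as the cyclohexene of the cycloaddition through the second bond C8–C9, leaving C6=C7. Suprafacial addition carries the E geometry of the enal into the cis relation of the C10 methyl and the C9 formyl group, and the E,E geometry of the diene into the cis relation of C4 (on C5) and the silyloxymethyl group (on C8); the aldehyde-endo transition state then places the C9 formyl cis to the C8 substituent and the tether anti across C5–C10, which gives the trans ring fusion and the axial C8 carbon. Absolute configuration follows from C3: in the chair-like tether the bulky silyloxy group sits equatorial, so one face pairing of diene and dienophile is preferred and the 3R centre relays to 5S, 8R, 9R and the quaternary C10. The step needs endo over exo selectivity (secured by the E-enal with the Lewis acid and the chair tether, closure being helped by the gem-dimethyl group) and π-facial selectivity (secured by the equatorial C3 silyloxy group); regiochemistry is fixed by the tether.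

Step 11
Reactants: 15 (1R,2R,4aS,6R,8aR)-6-[(tert-butyldimethylsilyl)oxy]-2-{[(tert-butyldiphenylsilyl)oxy]methyl}-5,5,8a-trimethyl-1,2,4a,5,6,7,8,8a-octahydronaphthalene-1-carbaldehyde
Product: 16 (1R,2R,4aS,6R,8aR)-6-[(tert-butyldimethylsilyl)oxy]-2-{[(tert-butyldiphenylsilyl)oxy]methyl}-5,5,8a-trimethyldecahydronaphthalene-1-carbaldehyde
Conditions: H2 (1 atm), 10% Pd/C, EtOAc, rt
Reagents that add atoms: none
Why: catalytic hydrogenation should saturate the cis-disubstituted C6=C7 alkene without reducing the hindered aldehyde or cleaving the silyl ethers in EtOAc; no stereocentre is created.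

Step 12
Reactants: 16 (1R,2R,4aS,6R,8aR)-6-[(tert-butyldimethylsilyl)oxy]-2-{[(tert-butyldiphenylsilyl)oxy]methyl}-5,5,8a-trimethyldecahydronaphthalene-1-carbaldehyde
Product: 17 tert-butyl({(1R,2R,4aS,6R,8aS)-6-[(tert-butyldimethylsilyl)oxy]-1-ethenyl-5,5,8a-trimethyldecahydronaphthalen-2-yl}methoxy)diphenylsilane
Conditions: Ph3PCH3Br, KN(SiMe3)2, THF, 0 °C; then 16, −78 to 0 °C
Reagents that add atoms: methylenetriphenylphosphorane, C=P(c1ccccc1)(c1ccccc1)c1ccccc1 (from methyltriphenylphosphonium bromide)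
Why: Wittig methylenation with the small unstabilised ylide should be faster than enolisation at low temperature, so C9 keeps its configuration.

Step 13
Reactants: 18 methyl but-2-ynoate
Product: 19 methyl (2Z)-3-iodobut-2-enoate
Conditions: NaI, AcOH, 110 °C
Reagents that add atoms: sodium iodide, [Na+].[I-]
Why: conjugate hydroiodination of the ynoate (iodide addition, then protonation) should give the Z-β-iodo enoate with iodine cis to the ester.

Step 14
Reactants: 17 tert-butyl({(1R,2R,4aS,6R,8aS)-6-[(tert-butyldimethylsilyl)oxy]-1-ethenyl-5,5,8a-trimethyldecahydronaphthalen-2-yl}methoxy)diphenylsilane; 19 methyl (2Z)-3-iodobut-2-enoate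
Product: 21 methyl (2Z)-5-[(1R,2R,4aS,6R,8aS)-6-[(tert-butyldimethylsilyl)oxy]-2-{[(tert-butyldiphenylsilyl)oxy]methyl}-5,5,8a-trimethyldecahydronaphthalen-1-yl]-3-methylpent-2-enoate, via alkylborane 20 (not isolated)
Conditions: 9-BBN (0.5 M in THF), 0 °C to rt; then 19, Pd(dppf)Cl2 (5 mol %), AsPh3 (5 mol %), Cs2CO3, DMF/THF/H2O, rt
Reagents that add atoms: none
Why: 9-BBN hydroborates the monosubstituted vinyl group at its terminal carbon, and the B-alkyl Suzuki–Miyaura coupling should proceed with retention of the alkenyl iodide geometry, giving the 13Z enoate.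

Step 15
Reactants: 21 methyl (2Z)-5-[(1R,2R,4aS,6R,8aS)-6-[(tert-butyldimethylsilyl)oxy]-2-{[(tert-butyldiphenylsilyl)oxy]methyl}-5,5,8a-trimethyldecahydronaphthalen-1-yl]-3-methylpent-2-enoate
Product: 22 methyl (2Z)-5-[(1R,2R,4aS,6R,8aS)-6-hydroxy-2-(hydroxymethyl)-5,5,8a-trimethyldecahydronaphthalen-1-yl]-3-methylpent-2-enoate
Conditions: HF·pyridine (excess), THF/pyridine, 0 °C to 40 °C
Reagents that add atoms: none
Why: fluoride-driven desilylation should cleave both silyl ethers under mildly acidic conditions that leave the methyl ester, the Z-enoate and all stereocentres untouched.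

Step 16
Reactants: 22 methyl (2Z)-5-[(1R,2R,4aS,6R,8aS)-6-hydroxy-2-(hydroxymethyl)-5,5,8a-trimethyldecahydronaphthalen-1-yl]-3-methylpent-2-enoate
Product: 23 methyl (2Z)-5-[(1R,2R,4aS,6R,8aS)-2-formyl-6-hydroxy-5,5,8a-trimethyldecahydronaphthalen-1-yl]-3-methylpent-2-enoate (CNP0188570.2)
Conditions: TEMPO (10 mol %), PhI(OAc)2 (1.1 equiv), CH2Cl2, rt
Reagents that add atoms: none
Why: oxoammonium (TEMPO) oxidation should take the primary C17 alcohol in preference to the hindered secondary C3 alcohol next to the quaternary carbon, and the non-basic medium should keep the axial C8 formyl group from epimerising.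

**Compound list**

1 | geranyl acetate, (2E)-3,7-dimethylocta-2,6-dien-1-yl acetate | CC(C)=CCC/C(C)=C/COC(C)=O | starting material
2 | (±)-6,7-epoxygeranyl acetate, (2E)-5-(3,3-dimethyloxiran-2-yl)-3-methylpent-2-en-1-yl acetate (racemic) | CC1(C)OC1CC/C(C)=C/COC(C)=O | intermediate
3 | (2E)-6,7-dihydroxy-3,7-dimethyloct-2-en-1-yl acetate (racemic diol) | CC(C)(O)C(O)CC/C(C)=C/COC(C)=O | intermediate
4 | (2E)-3-methyl-6-oxohex-2-en-1-yl acetate | O=CCC/C(C)=C/COC(C)=O | intermediate
5 | (2E,6R)-6-[(diisopinocampheylboranyl)oxy]-3,7,7-trimethylnona-2,8-dien-1-yl acetate | CC(=O)OC/C=C(\C)CC[C@@H](OB([C@@H]1C[C@@H]2C[C@H]([C@H]1C)C2(C)C)[C@@H]1C[C@@H]2C[C@H]([C@H]1C)C2(C)C)C(C)(C)C=C | intermediate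
6 | (2E,6R)-6-hydroxy-3,7,7-trimethylnona-2,8-dien-1-yl acetate | CC(=O)OC/C=C(\C)CC[C@@H](O)C(C)(C)C=C | intermediate
7 | (2E,6R)-6-[(tert-butyldimethylsilyl)oxy]-3,7,7-trimethylnona-2,8-dien-1-yl acetate | CC(=O)OC/C=C(\C)CC[C@@H](O[Si](C)(C)C(C)(C)C)C(C)(C)C=C | intermediate
8 | (2E,6R)-6-[(tert-butyldimethylsilyl)oxy]-3,7,7-trimethylnona-2,8-dien-1-ol | OC/C=C(\C)CC[C@@H](O[Si](C)(C)C(C)(C)C)C(C)(C)C=C | intermediate
9 | (2E,6R)-6-[(tert-butyldimethylsilyl)oxy]-3,7,7-trimethylnona-2,8-dienal | O=C/C=C(\C)CC[C@@H](O[Si](C)(C)C(C)(C)C)C(C)(C)C=C | intermediate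
10 | prop-2-yn-1-ol | C#CCO | starting material
11 | tert-butyldiphenyl(prop-2-yn-1-yloxy)silane | C#CCO[Si](c1ccccc1)(c1ccccc1)C(C)(C)C | intermediate
12 | chlorobis(cyclopentadienyl)[(1E)-3-(tert-butyldiphenylsilyloxy)prop-1-en-1-yl]zirconium | Cl[Zr](/C=C/CO[Si](c1ccccc1)(c1ccccc1)C(C)(C)C)(C1C=CC=C1)C1C=CC=C1 | intermediate
13 | tert-butyl{[(2E)-3-iodoprop-2-en-1-yl]oxy}diphenylsilane | I/C=C/CO[Si](c1ccccc1)(c1ccccc1)C(C)(C)C | intermediate
14 | (2E,6R,8E,10E)-6-[(tert-butyldimethylsilyl)oxy]-12-[(tert-butyldiphenylsilyl)oxy]-3,7,7-trimethyldodeca-2,8,10-trienal | O=C/C=C(\C)CC[C@@H](O[Si](C)(C)C(C)(C)C)C(C)(C)/C=C/C=C/CO[Si](c1ccccc1)(c1ccccc1)C(C)(C)C | intermediate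
15 | (1R,2R,4aS,6R,8aR)-6-[(tert-butyldimethylsilyl)oxy]-2-{[(tert-butyldiphenylsilyl)oxy]methyl}-5,5,8a-trimethyl-1,2,4a,5,6,7,8,8a-octahydronaphthalene-1-carbaldehyde | O=C[C@@H]1[C@H](CO[Si](c3ccccc3)(c3ccccc3)C(C)(C)C)C=C[C@@H]2C(C)(C)[C@H](O[Si](C)(C)C(C)(C)C)CC[C@@]12C | intermediate
16 | (1R,2R,4aS,6R,8aR)-6-[(tert-butyldimethylsilyl)oxy]-2-{[(tert-butyldiphenylsilyl)oxy]methyl}-5,5,8a-trimethyldecahydronaphthalene-1-carbaldehyde | O=C[C@@H]1[C@H](CO[Si](c3ccccc3)(c3ccccc3)C(C)(C)C)CC[C@@H]2C(C)(C)[C@H](O[Si](C)(C)C(C)(C)C)CC[C@@]12C | intermediate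
17 | tert-butyl({(1R,2R,4aS,6R,8aS)-6-[(tert-butyldimethylsilyl)oxy]-1-ethenyl-5,5,8a-trimethyldecahydronaphthalen-2-yl}methoxy)diphenylsilane | C=C[C@@H]1[C@H](CO[Si](c3ccccc3)(c3ccccc3)C(C)(C)C)CC[C@@H]2C(C)(C)[C@H](O[Si](C)(C)C(C)(C)C)CC[C@@]12C | intermediate
18 | methyl but-2-ynoate | CC#CC(=O)OC | starting material
19 | methyl (2Z)-3-iodobut-2-enoate | COC(=O)/C=C(/C)I | intermediate
20 | 9-{2-[(1R,2R,4aS,6R,8aS)-6-[(tert-butyldimethylsilyl)oxy]-2-{[(tert-butyldiphenylsilyl)oxy]methyl}-5,5,8a-trimethyldecahydronaphthalen-1-yl]ethyl}-9-borabicyclo[3.3.1]nonane | C(C[C@@H]1[C@H](CO[Si](c3ccccc3)(c3ccccc3)C(C)(C)C)CC[C@@H]2C(C)(C)[C@H](O[Si](C)(C)C(C)(C)C)CC[C@@]12C)B1C2CCCC1CCC2 | intermediate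
21 | methyl (2Z)-5-[(1R,2R,4aS,6R,8aS)-6-[(tert-butyldimethylsilyl)oxy]-2-{[(tert-butyldiphenylsilyl)oxy]methyl}-5,5,8a-trimethyldecahydronaphthalen-1-yl]-3-methylpent-2-enoate | COC(=O)/C=C(/C)CC[C@@H]1[C@H](CO[Si](c3ccccc3)(c3ccccc3)C(C)(C)C)CC[C@@H]2C(C)(C)[C@H](O[Si](C)(C)C(C)(C)C)CC[C@@]12C | intermediate
22 | methyl (2Z)-5-[(1R,2R,4aS,6R,8aS)-6-hydroxy-2-(hydroxymethyl)-5,5,8a-trimethyldecahydronaphthalen-1-yl]-3-methylpent-2-enoate | COC(=O)/C=C(/C)CC[C@@H]1[C@H](CO)CC[C@@H]2C(C)(C)[C@H](O)CC[C@@]12C | intermediate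
23 | methyl (2Z)-5-[(1R,2R,4aS,6R,8aS)-2-formyl-6-hydroxy-5,5,8a-trimethyldecahydronaphthalen-1-yl]-3-methylpent-2-enoate | COC(=O)/C=C(/C)CC[C@@H]1[C@H](C=O)CC[C@@H]2C(C)(C)[C@H](O)CC[C@@]12C | target

**Step count**

Total steps: 16. Longest linear sequence: 13 (steps 1–6, 9–12, 14–16).

**Steps most likely to fail, with fallbacks**

Step 10 (intramolecular Diels–Alder). The neutral aluminium Lewis acid may activate the β,β-disubstituted enal too weakly for bond formation at the congested C5–C10 junction. Slow cyclisation would then be overtaken by ionisation of the dienylic silyl ether or by a less selective thermal background reaction. The fallback uses a cationic dienophile (Gassman-type ionic Diels–Alder reaction) and sets out from 14. Acetalisation with 1,2-bis(trimethylsilyloxy)ethane and catalytic TMSOTf in CH2Cl2 at −78 °C should give the trienyl dioxolane F1. Catalytic TfOH in CH2Cl2 at −78 to −40 °C should then open the acetal to an alkoxyallyl cation, which cyclises through the same endo, equatorial-silyloxy transition state and recloses to the octalin dioxolane F2. Hydrolysis with PPTS in wet acetone at 50 °C returns to 15.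

Step 9 (Heck coupling). The hindered vinyl group next to the quaternary carbon may insert slowly, so that the alkenylpalladium species decomposes or homocouples, and the palladium hydride may re-add to the new diene and move the double bonds. The fallback separates the two events and sets out from 9. Cross-metathesis with vinylboronic acid pinacol ester (second-generation Hoveyda–Grubbs catalyst, CH2Cl2, 40 °C) should give the E-alkenylboronate F3. Suzuki–Miyaura coupling of F3 with 13 (Pd(dppf)Cl2, K3PO4, THF/H2O, rt) returns to 14.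

Step 14 (B-alkyl Suzuki coupling). Transfer of the congested alkyl group from boron to palladium may be slow, so that protodeboronation and β-hydride elimination compete, and the aqueous base may isomerise or hydrolyse the Z-iodoenoate. The fallback is a base-free Negishi coupling and sets out from 17. Hydroboration with 9-BBN followed by NaOH/H2O2 should give the primary alcohol F4. Iodination with I2, PPh3 and imidazole in CH2Cl2 gives the primary iodide F5. Zinc insertion (Zn dust, LiCl, THF, 40 °C) gives the alkylzinc iodide F6, and coupling of F6 with 19 (Pd(PPh3)4, THF/DMA, rt) returns to 21 with retention of the Z geometry.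

Further compounds
F1 | step 10 | 2-[(1E,5R,7E,9E)-5-[(tert-butyldimethylsilyl)oxy]-11-[(tert-butyldiphenylsilyl)oxy]-2,6,6-trimethylundeca-1,7,9-trien-1-yl]-1,3-dioxolane | C1COC(O1)/C=C(\C)CC[C@@H](O[Si](C)(C)C(C)(C)C)C(C)(C)/C=C/C=C/CO[Si](c1ccccc1)(c1ccccc1)C(C)(C)C
F2 | step 10 | 2-[(1R,2R,4aS,6R,8aR)-6-[(tert-butyldimethylsilyl)oxy]-2-{[(tert-butyldiphenylsilyl)oxy]methyl}-5,5,8a-trimethyl-1,2,4a,5,6,7,8,8a-octahydronaphthalen-1-yl]-1,3-dioxolane | C4COC(O4)[C@@H]1[C@H](CO[Si](c3ccccc3)(c3ccccc3)C(C)(C)C)C=C[C@@H]2C(C)(C)[C@H](O[Si](C)(C)C(C)(C)C)CC[C@@]12C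
F3 | step 9 | (2E,6R,8E)-6-[(tert-butyldimethylsilyl)oxy]-3,7,7-trimethyl-9-(4,4,5,5-tetramethyl-1,3,2-dioxaborolan-2-yl)nona-2,8-dienal | O=C/C=C(\C)CC[C@@H](O[Si](C)(C)C(C)(C)C)C(C)(C)/C=C/B1OC(C)(C)C(C)(C)O1
F4 | step 14 | 2-[(1R,2R,4aS,6R,8aS)-6-[(tert-butyldimethylsilyl)oxy]-2-{[(tert-butyldiphenylsilyl)oxy]methyl}-5,5,8a-trimethyldecahydronaphthalen-1-yl]ethan-1-ol | OCC[C@@H]1[C@H](CO[Si](c3ccccc3)(c3ccccc3)C(C)(C)C)CC[C@@H]2C(C)(C)[C@H](O[Si](C)(C)C(C)(C)C)CC[C@@]12C
F5 | step 14 | tert-butyl({(1R,2R,4aS,6R,8aS)-6-[(tert-butyldimethylsilyl)oxy]-1-(2-iodoethyl)-5,5,8a-trimethyldecahydronaphthalen-2-yl}methoxy)diphenylsilane | ICC[C@@H]1[C@H](CO[Si](c3ccccc3)(c3ccccc3)C(C)(C)C)CC[C@@H]2C(C)(C)[C@H](O[Si](C)(C)C(C)(C)C)CC[C@@]12C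
F6 | step 14 | {2-[(1R,2R,4aS,6R,8aS)-6-[(tert-butyldimethylsilyl)oxy]-2-{[(tert-butyldiphenylsilyl)oxy]methyl}-5,5,8a-trimethyldecahydronaphthalen-1-yl]ethyl}zinc iodide | I[Zn]CC[C@@H]1[C@H](CO[Si](c3ccccc3)(c3ccccc3)C(C)(C)C)CC[C@@H]2C(C)(C)[C@H](O[Si](C)(C)C(C)(C)C)CC[C@@]12C
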